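In a one-step, pseudo-first-order world ln c_substrate falls on a straight line. Monday's readings do not: they fall at 1.17 min⁻¹ up to the first reading and at 0.214 min⁻¹ between the last two, while the substrate charged equals 40.0% of the partner charged.

all flasks: substrate 0.0020 M; initiator 0.20 mM
- Monday's: coupling partner 5 mM; run made earlier
- Tuesday's: coupling partner 8.2 mM; run made earlier
- gamma: coupling partner 6.00 mM; time 0.80 min
- zeta: coupling partner 4.00 mM; time 2.5 min

| run | time / min | target / % | substrate / % |
|---|---|---|---|
| Monday's | 0.333 | 30.9 | 67.8 |
| Monday's | 0.667 | 44.6 | 53.8 |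
| Monday's | 1.00 | 52.8 | 45.0 |
| Monday's | 1.33 | 58.0 | 38.3 |
| Monday's | 2.00 | 63.8 | 31.6 |
| Monday's | 2.50 | 67.1 | 28.4 |
| Tuesday's | 0.167 | 26.3 | 73.0 |
| Tuesday's | 0.417 | 45.2 | 52.9 |
| Tuesday's | 0.667 | 56.1 | 43.0 |
| Tuesday's | 1.00 | 65.2 | 32.8 |
| Tuesday's | 1.50 | 72.3 | 24.3 |
| Tuesday's | 2.00 | 77.6 | 18.5 |
| Tuesday's | 2.50 | 79.8 | 15.8 |

(standard deviation of a reading: 0.3 percentage points)

- which one finishes higher in amount of target, in percent of the substrate charged ("neither" within 2 percentage points) (gamma / zeta / neither)
- amount of target at the end, in percent of the substrate charged, gamma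
- amount of target at the end, in percent of the substrate charged, zeta



So I try one number, the partner dose D: partner charge times time, over the same product at Monday's 1.00 min reading. Gamma has 0.960 and zeta 2.00. At these charges of substrate and initiator, equal D should mean equal target, however the dose is split between charge and time.

Early it holds: Monday's at D 0.667 reads 44.6%, Tuesday's at D 0.684 reads 45.2%. Late it does not: D 2.50 reads 67.1% on Monday, D 2.46 reads 72.3% on Tuesday. So zeta needs a charge correction, scaled from that gap; gamma, early, does not.

gamma, between Monday's readings: 51.8%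

zeta, Monday's 2.00 min reading 63.8%, corrected: 62.2%

The forecast says zeta, with 52% and 60%, holding that “the initiator must be dying”; my zeta stands higher than its figure.

Gamma ends at 53.0% and zeta at 60.9%, so zeta finishes higher.

    coupling partner + first chain carrier → target + second chain carrier (k = 2.65 × 10⁵ M⁻¹ s⁻¹)
    2 second chain carrier → ended chains A (k = 1.90 × 10⁸ M⁻¹ s⁻¹)
    substrate + second chain carrier → by-product + first chain carrier (k = 1.55 × 10⁶ M⁻¹ s⁻¹)
    2 coupling partner → homo dimer (k = 8.09 M⁻¹ s⁻¹)
    initiator → 2 initiating radical (k = 0.00185 s⁻¹)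
    2 first chain carrier → ended chains B (k = 1.80 × 10⁸ M⁻¹ s⁻¹)
    substrate + initiating radical → capped initiator + first chain carrier (k = 4.00 × 10⁷ M⁻¹ s⁻¹)

In gamma at 0.800 min, partner goes to homo dimer 1.1 times as fast as into target, with 13% of the partner and 92% of the initiator left. D times 4.85 is a flask's time over the first half-life of its partner charge by the homo dimer step, so gamma's time is 4.66 of that first half-life. Gamma read at 2.0 min has D 2.40 and holds 69.3% target, against Monday's 67.1% and Tuesday's 72.3% at nearby doses.

(The data are calculated with constants of no real substance; the scatter is artificial.)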